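(The numbers in the tables were computed for an exercise; the scatter is artificial.)

| flask | substrate | remark | time |
|---|---|---|---|
| maple | 2.9 M | run made earlier |  |
| delta | 2.1 M |  | 4.0 min |
| gamma | 2.1 M |  | 15 min |
| theta | 2.1 M |  | 8.0 min |

- maple (time / min: target / %, substrate / %): 0.200: 2, 96; 0.667: 7, 77; 1.00: 16, 68; 1.50: 17, 57; 2.50: 30, 41

(standard deviation of a reading: 2 percentage points)

- in percentages every species weighs as the substrate in it: one idle adduct counts as two
- for target the idle adduct is counted in
- steps thought possible: substrate -> target; substrate -> side product; substrate + target <-> idle adduct
- in an amount of target, one idle adduct counts as one target

- which of the two there is more of at the end, delta (side product / target)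
- which of the two there is more of at the end, gamma (side product / target)
- which of the two there is more of at the end, theta (side product / target)
- final target, as a percentage of the substrate charged, in delta
- final target, as a percentage of the substrate charged, in gamma
- final target, as a percentage of the substrate charged, in theta

Start with the easy step: take the fraction of substrate left in maple and add up its area against time by trapezoids, which gives an exposure, E, of 1.64 min of full charge by 2.50 min.

Target, with the idle adduct counted in, is made from free substrate, and binding neither adds to that count nor takes from it, so divide the 30 % of target by E to get the target made per minute of exposure, k_T = 0.182 min⁻¹.

Which product leads? Maple's last reading has 59.0 % of the substrate gone, and target accounts for 30 %, so side product and bound substrate together hold 29.0 %, which puts target level or ahead, though that margin lies inside the scatter. Both products draw on the same free substrate, so their ratio, the selectivity factor, should hold along a run, and the 1.03 read in maple can only rise with any bound substrate taken out of the remainder; I therefore commit to target in delta, gamma and theta.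

How much target? Take maple's decay constant, k_d, the natural logarithm of charged over left divided by the time, which is 0.357 min⁻¹ at the last reading, so that exposure is the fraction gone divided by k_d. Multiplying by k_T gives 38.9 % for delta, 50.7 % for gamma and 48.0 % for theta.

The forecast, reasoning that “Target tracks substrate consumed at a steady ratio”, chose side product in each flask, with 35 %, 46 % and 44 % of target for delta, gamma and theta.

The flasks give target 39.3 % in delta, 62.8 % in gamma and 53.0 % in theta, ahead of side product at 16.1 %, 25.8 % and 21.7 %. Gamma still holds 4.70 % of substrate at 15 min, more than the 0.472 % my exponential left. Put k_T on the real curve: theta's substrate falls from 28.2 % at 4.00 min to 12.6 % at 8.00 min, which gives 15 percentage points of new target, and theta's target rises by 14 points over those minutes.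

    substrate → target (k = 0.00302 s⁻¹)
    substrate → side product (k = 0.00124 s⁻¹)
    substrate + target ⇌ idle adduct, settled at all times (K = 1.20 L mol⁻¹)

For the neighbouring flask, delta read at 10 min, start from theta's 53.0 % at 8.0 min, since the two have the same charge, and add k_T times the mean substrate over the extra time, which gives 56.9 %. The computed result is 56.8 %.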